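**Plan**

- Retrosynthesis: the three benzyl ethers come off last; the O1–C2 bond of the dihydrofuran ring is cut next; then the C3–aryl bond (3,5-dioxygenated ring) and the C2–aryl bond (4-oxygenated ring) are cut together, leaving a ring A (E)-vinylboronate, an aryl triflate and an aryllithium.
- Enabling feature (benzofuran numbering): C2 and C3 are adjacent benzylic stereocentres that each carry one aryl ring, and C3 sits on ring A between two equivalent oxygen-bearing carbons (C4–OH and C7a–O1). Two aryl groups can therefore be added across a ring A vinylboron unit, and either oxygen can close the ring.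
- Forward, ring A piece: resveratrol is MOM-protected, hydrogenated, lithiated between the two ring A acetal oxygens and formylated; the aldehyde becomes the alkyne and then the (E)-alkenyl boronate of the hindered cis-diol "mac".
- The open chain is joined in one three-component step (aryllithium on boron, aryl triflate on palladium) that forms both C–aryl bonds; C–B is then oxidised to C–OH.
- The only ring closure comes late: acid removes the MOM groups and a ring A phenol closes O1–C2; hydrogenolysis frees the last three phenols.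
- Stereochemistry: C3 comes from the chiral diphosphine on palladium; C2 comes from the anti 1,2-shift across the E alkene, is kept in the oxidation, and ends trans to C3 in the ring closure (net inversion, under control of C3).

Key step: step 8

Assumption: the ferrocenyl diphosphine enantiomer written in step 8 is taken to be the one that sends palladium to the Re face of the alkene carbon next to ring A in 10; if the sense of induction is the opposite, the mirror-image ligand is used and nothing else changes.

**Route**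

Step 1
Reactants: 1 resveratrol
Product: 2 (E)-1,3-bis(methoxymethoxy)-5-{2-[4-(methoxymethoxy)phenyl]ethenyl}benzene
Conditions: NaH, MOMCl, DMF, 0 °C → rt
Reagents that add atoms: chloromethyl methyl ether, COCCl
Why: Williamson-type O-alkylation of the three phenoxides gives MOM acetals that are stable to base, organolithium reagents and hydrogenation and that direct the later ortho-lithiation; no stereocentre is formed.

Step 2
Reactants: 2 (E)-1,3-bis(methoxymethoxy)-5-{2-[4-(methoxymethoxy)phenyl]ethenyl}benzene
Product: 3 1,3-bis(methoxymethoxy)-5-{2-[4-(methoxymethoxy)phenyl]ethyl}benzene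
Conditions: H2 (1 atm), 10% Pd/C, EtOAc, rt
Reagents that add atoms: none
Why: Heterogeneous catalytic hydrogenation saturates the stilbene double bond to the bibenzyl while aryl MOM ethers are inert to hydrogen over palladium on carbon; no stereocentre is formed.

Step 3
Reactants: 3 1,3-bis(methoxymethoxy)-5-{2-[4-(methoxymethoxy)phenyl]ethyl}benzene
Product: 5 2,6-bis(methoxymethoxy)-4-{2-[4-(methoxymethoxy)phenyl]ethyl}benzaldehyde, via ring A aryllithium 4 (not isolated)
Conditions: n-BuLi (1.05 equiv), THF, 0 °C; DMF, 0 °C → rt; H2O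
Reagents that add atoms: N,N-dimethylformamide, CN(C)C=O
Why: Directed ortho-metalation should occur at the ring A position between the two acetal oxygens, which is activated by both directing groups, in preference to the positions next to the single acetal oxygen of the other ring, and DMF formylates the aryllithium; no stereocentre is formed.

Step 4
Reactants: 5 2,6-bis(methoxymethoxy)-4-{2-[4-(methoxymethoxy)phenyl]ethyl}benzaldehyde
Product: 6 2-ethynyl-1,3-bis(methoxymethoxy)-5-{2-[4-(methoxymethoxy)phenyl]ethyl}benzene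
Conditions: dimethyl (1-diazo-2-oxopropyl)phosphonate, K2CO3, MeOH/THF, rt
Reagents that add atoms: dimethyl (1-diazo-2-oxopropyl)phosphonate, COP(=O)(OC)C(=[N+]=[N-])C(C)=O
Why: Seyferth–Gilbert homologation with the Ohira–Bestmann reagent converts the non-enolisable aryl aldehyde to the terminal alkyne under mild basic conditions that leave the acetals untouched; no stereocentre is formed.

Step 5
Reactants: 7 acenaphthoquinone
Product: 8 (1R,2S)-1,2-dimethyl-1,2-dihydroacenaphthylene-1,2-diol (cis, meso; "mac diol")
Conditions: AlMe3 (4 equiv), toluene, 0 °C → rt; aqueous work-up; recrystallisation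
Reagents that add atoms: trimethylaluminium, C[Al](C)C
Why: Twofold 1,2-addition of methyl groups to the 1,2-diketone, the second under chelation by the first aluminium alkoxide, should give mainly the cis (meso) diol, the isomer that can span boron, and recrystallisation removes any trans isomer.

Step 6
Reactants: 6 2-ethynyl-1,3-bis(methoxymethoxy)-5-{2-[4-(methoxymethoxy)phenyl]ethyl}benzene; 8 mac diol
Product: 10 cis-1,2-dimethylacenaphthylene-1,2-diyl ester of (E)-2-{2,6-bis(methoxymethoxy)-4-[2-(4-(methoxymethoxy)phenyl)ethyl]phenyl}ethenylboronic acid [alkenyl B(mac) ester], via alkenyl catecholboronate 9 (not isolated)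
Conditions: catecholborane, THF, 65 °C; then 8, rt; wash with aq NaHCO3
Reagents that add atoms: catecholborane, B1Oc2ccccc2O1
Why: Hydroboration of the terminal alkyne with catecholborane is a syn, anti-Markovnikov addition that fixes the E geometry, and the labile catechol ester exchanges with the ditertiary cis-diol 8 (transesterification) to give the hindered boronate; no stereocentre is formed.

Step 7
Reactants: 11 3,5-bis(benzyloxy)phenol
Product: 12 3,5-bis(benzyloxy)phenyl trifluoromethanesulfonate
Conditions: Tf2O, pyridine, CH2Cl2, 0 °C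
Reagents that add atoms: trifluoromethanesulfonic anhydride, O=S(=O)(OS(=O)(=O)C(F)(F)F)C(F)(F)F
Why: O-sulfonylation of the phenol gives the aryl triflate, the electrophile of the key step, and leaves the benzyl ethers unchanged; no stereocentre is formed.

Step 8
Reactants: 13 1-(benzyloxy)-4-bromobenzene; 10 alkenyl B(mac) ester; 12 3,5-bis(benzyloxy)phenyl trifluoromethanesulfonate
Product: 16 B(mac) ester of (1R,2S)-1-[4-(benzyloxy)phenyl]-2-[3,5-bis(benzyloxy)phenyl]-2-{2,6-bis(methoxymethoxy)-4-[2-(4-(methoxymethoxy)phenyl)ethyl]phenyl}ethylboronic acid, via 4-(benzyloxy)phenyllithium 14 (not isolated), via lithium boron ate complex 15 (not isolated)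
Conditions: 13, t-BuLi (2.0 equiv), Et2O, −78 °C; add 10, −78 °C → rt; evaporate, THF; 12, NaOTf, Pd(OAc)2 (2 mol%), (SP,S′P)-1,1′-bis(diphenylphosphino)-2,2′-bis[(R)-α-(dimethylamino)benzyl]ferrocene (2.4 mol%), 60 °C
Reagents that add atoms: none
Why: Aryllithium 14 adds to the trigonal boron of 10 to give the four-coordinate boronate 15; the cationic divalent arylpalladium complex formed from triflate 12 and zerovalent palladium binds the alkene of 15, the 4-(benzyloxy)phenyl group shifts from boron to C2 anti to palladium while palladium bonds to C3 (metal-induced 1,2-metallate rearrangement), and reductive elimination then forms the C3–aryl bond with retention. The closest known reaction is the enantioselective palladium-catalysed conjunctive cross-coupling of β-substituted alkenyl B(mac) ate complexes, formed from aryllithium reagents, with aryl triflates; no ring is closed. C3 is controlled by the chiral ferrocenyl diphosphine, which selects the Re face of the ring A-bearing alkene carbon for palladium, and C2 is controlled by the anti course of the shift across the E double bond, so the 1R,2S open-chain boronate should result. The step needs the metallate shift to win over direct transfer of the alkenyl group to palladium (Suzuki–Miyaura coupling) and over β-hydride loss: the hindered ditertiary mac diol on boron suppresses alkenyl transfer, NaOTf removes the bromide that would block the cationic palladium centre, and the wide-bite-angle diphosphine favours fast reductive elimination. The doubly ortho-substituted ring A is already bonded to carbon, so the most hindered aryl group never has to be transferred at the metal.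

Step 9
Reactants: 16 B(mac) ester of the (1R,2S)-triarylethylboronic acid
Product: 17 (1R,2S)-1-[4-(benzyloxy)phenyl]-2-[3,5-bis(benzyloxy)phenyl]-2-{2,6-bis(methoxymethoxy)-4-[2-(4-(methoxymethoxy)phenyl)ethyl]phenyl}ethan-1-ol
Conditions: 3 M NaOH, 30% H2O2, THF, 0 °C → rt
Reagents that add atoms: hydrogen peroxide, OO
Why: Oxidation of the secondary benzylic boronate with basic hydrogen peroxide proceeds by 1,2-shift of carbon from boron to oxygen with retention, so the carbinol carbon keeps the configuration set in step 8 (1R) and C3 is not touched, while acetals and benzyl ethers are stable to these conditions.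

Step 10
Reactants: 17 (1R,2S)-triarylethanol
Product: 19 (2S,3S)-2-[4-(benzyloxy)phenyl]-3-[3,5-bis(benzyloxy)phenyl]-6-[2-(4-hydroxyphenyl)ethyl]-2,3-dihydro-1-benzofuran-4-ol (trans), via triphenolic alcohol 18 (not isolated)
Conditions: conc. HCl (cat.), MeOH/THF, rt → 40 °C
Reagents that add atoms: none
Why: Acid-catalysed acetal cleavage frees the ring A phenols and the 4-benzyloxybenzylic alcohol ionises under the same conditions, so a flanking phenol closes the O1–C2 bond by intramolecular trapping of the benzylic cation (the cyclisation used for pterocarpans and trans-2,3-diaryl-2,3-dihydrobenzofurans); C2 is formed anti to the C3 aryl group under control of C3, which is the net inversion of the carbinol centre of 17 and also the thermodynamically favoured trans isomer, and C3 is untouched.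

Step 11
Reactants: 19 (2S,3S)-tribenzyl ether
Product: 20 (2S,3S)-3-(3,5-dihydroxyphenyl)-2-(4-hydroxyphenyl)-6-[2-(4-hydroxyphenyl)ethyl]-2,3-dihydro-1-benzofuran-4-ol (target)
Conditions: H2 (1 atm), 10% Pd/C, EtOAc/MeOH, rt
Reagents that add atoms: none
Why: Hydrogenolysis of the three benzyl aryl ethers under neutral conditions should be faster than cleavage of the cyclic benzylic C2–O1 bond (as in the debenzylation of O-benzylated 2-arylchromans), so both stereocentres are kept and the target is released.

**Compound list**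

1 | resveratrol | Oc1ccc(/C=C/c2cc(O)cc(O)c2)cc1 | starting material
2 | (E)-1,3-bis(methoxymethoxy)-5-{2-[4-(methoxymethoxy)phenyl]ethenyl}benzene | COCOc1ccc(/C=C/c2cc(OCOC)cc(OCOC)c2)cc1 | intermediate
3 | 1,3-bis(methoxymethoxy)-5-{2-[4-(methoxymethoxy)phenyl]ethyl}benzene | COCOc1ccc(CCc2cc(OCOC)cc(OCOC)c2)cc1 | intermediate
4 | {2,6-bis(methoxymethoxy)-4-[2-(4-(methoxymethoxy)phenyl)ethyl]phenyl}lithium | [Li]c1c(OCOC)cc(CCc2ccc(OCOC)cc2)cc1OCOC | intermediate (not isolated)
5 | 2,6-bis(methoxymethoxy)-4-{2-[4-(methoxymethoxy)phenyl]ethyl}benzaldehyde | O=Cc1c(OCOC)cc(CCc2ccc(OCOC)cc2)cc1OCOC | intermediate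
6 | 2-ethynyl-1,3-bis(methoxymethoxy)-5-{2-[4-(methoxymethoxy)phenyl]ethyl}benzene | C#Cc1c(OCOC)cc(CCc2ccc(OCOC)cc2)cc1OCOC | intermediate
7 | acenaphthoquinone | O=C1C(=O)c2cccc3cccc1c23 | starting material
8 | (1R,2S)-1,2-dimethyl-1,2-dihydroacenaphthylene-1,2-diol (cis, mac diol) | C[C@@]1(O)c2cccc3cccc(c23)[C@]1(C)O | intermediate
9 | 2-[(E)-2-{2,6-bis(methoxymethoxy)-4-[2-(4-(methoxymethoxy)phenyl)ethyl]phenyl}ethenyl]-1,3,2-benzodioxaborole | COCOc1ccc(CCc2cc(OCOC)c(/C=C/B3Oc4ccccc4O3)c(OCOC)c2)cc1 | intermediate (not isolated)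
10 | cis-1,2-dimethylacenaphthylene-1,2-diyl ester of (E)-2-{2,6-bis(methoxymethoxy)-4-[2-(4-(methoxymethoxy)phenyl)ethyl]phenyl}ethenylboronic acid | COCOc1ccc(CCc2cc(OCOC)c(/C=C/B3O[C@]4(C)c5cccc6cccc(c56)[C@]4(C)O3)c(OCOC)c2)cc1 | intermediate
11 | 3,5-bis(benzyloxy)phenol | Oc1cc(OCc2ccccc2)cc(OCc2ccccc2)c1 | starting material
12 | 3,5-bis(benzyloxy)phenyl trifluoromethanesulfonate | O=S(=O)(Oc1cc(OCc2ccccc2)cc(OCc2ccccc2)c1)C(F)(F)F | intermediate
13 | 1-(benzyloxy)-4-bromobenzene | Brc1ccc(OCc2ccccc2)cc1 | starting material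
14 | 4-(benzyloxy)phenyllithium | [Li]c1ccc(OCc2ccccc2)cc1 | intermediate (not isolated)
15 | lithium [4-(benzyloxy)phenyl][(E)-2-(ring A aryl)ethenyl](cis-1,2-dimethylacenaphthylene-1,2-diolato)borate (configuration at boron not defined) | [Li+].COCOc1ccc(CCc2cc(OCOC)c(/C=C/[B-]3(c4ccc(OCc5ccccc5)cc4)O[C@]4(C)c5cccc6cccc(c56)[C@]4(C)O3)c(OCOC)c2)cc1 | intermediate (not isolated)
16 | B(mac) ester of (1R,2S)-1-[4-(benzyloxy)phenyl]-2-[3,5-bis(benzyloxy)phenyl]-2-{2,6-bis(methoxymethoxy)-4-[2-(4-(methoxymethoxy)phenyl)ethyl]phenyl}ethylboronic acid | B1(O[C@]2(C)c3cccc4cccc(c34)[C@]2(C)O1)[C@@H](c1ccc(OCc2ccccc2)cc1)[C@H](c1c(OCOC)cc(CCc2ccc(OCOC)cc2)cc1OCOC)c1cc(OCc2ccccc2)cc(OCc2ccccc2)c1 | intermediate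
17 | (1R,2S)-1-[4-(benzyloxy)phenyl]-2-[3,5-bis(benzyloxy)phenyl]-2-{2,6-bis(methoxymethoxy)-4-[2-(4-(methoxymethoxy)phenyl)ethyl]phenyl}ethan-1-ol | O[C@@H](c1ccc(OCc2ccccc2)cc1)[C@H](c1c(OCOC)cc(CCc2ccc(OCOC)cc2)cc1OCOC)c1cc(OCc2ccccc2)cc(OCc2ccccc2)c1 | intermediate
18 | (1R,2S)-1-[4-(benzyloxy)phenyl]-2-[3,5-bis(benzyloxy)phenyl]-2-{2,6-dihydroxy-4-[2-(4-hydroxyphenyl)ethyl]phenyl}ethan-1-ol | O[C@@H](c1ccc(OCc2ccccc2)cc1)[C@H](c1c(O)cc(CCc2ccc(O)cc2)cc1O)c1cc(OCc2ccccc2)cc(OCc2ccccc2)c1 | intermediate (not isolated)
19 | (2S,3S)-2-[4-(benzyloxy)phenyl]-3-[3,5-bis(benzyloxy)phenyl]-6-[2-(4-hydroxyphenyl)ethyl]-2,3-dihydro-1-benzofuran-4-ol | Oc1ccc(CCc2cc(O)c3c(c2)O[C@H](c2ccc(OCc4ccccc4)cc2)[C@H]3c2cc(OCc3ccccc3)cc(OCc3ccccc3)c2)cc1 | intermediate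
20 | (2S,3S)-3-(3,5-dihydroxyphenyl)-2-(4-hydroxyphenyl)-6-[2-(4-hydroxyphenyl)ethyl]-2,3-dihydro-1-benzofuran-4-ol | Oc1ccc(CCc2cc(O)c3c(c2)O[C@H](c2ccc(O)cc2)[C@H]3c2cc(O)cc(O)c2)cc1 | target

**Step count**

Total: 11 steps. Longest linear sequence: 9 steps (steps 1, 2, 3, 4, 6, 8, 9, 10, 11 from resveratrol); steps 5 and 7 are side branches.

**Steps most likely to fail, with fallbacks**

Step 8. What may go wrong: direct transfer of the alkenyl group from boron to palladium (Suzuki–Miyaura coupling to a stilbene), slow binding of the alkene next to the doubly ortho-substituted ring A, or poor facial selectivity. The fallback makes the two aryl–carbon bonds and both stereocentres one after the other by Matteson homologation under control of a C2-symmetric diol on boron.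
- Commercial 3,5-bis(benzyloxy)phenylboronic acid is condensed with (1S,2S)-1,2-dicyclohexylethane-1,2-diol (MgSO4, CH2Cl2) to the aryl dioxaborolane F1.
- LiCHCl2 (THF, −100 °C) and then ZnCl2 insert a chloromethine carbon with aryl migration to give the (R)-α-chlorobenzyl boronate F2, which is used without isolation.
- Aryllithium 4, made from 3 as in step 3, adds to boron and shifts to carbon with inversion, displacing chloride, to give the (S)-diarylmethyl boronate F3, which carries the C3 configuration of the target.
- A second LiCHCl2/ZnCl2 homologation gives the (1R,2S)-α-chloro boronate F4, again not isolated.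
- 4-(Benzyloxy)phenyllithium 14, made from 13 as in step 8, displaces chloride with inversion to give the (1S,2S)-triarylethyl boronate F5, which has C3 as in 16 and the opposite configuration at the boron-bearing carbon.
- NaOH/H2O2 gives the (1S,2S)-alcohol F6, the carbinol epimer of 17. The acid treatment of step 10 converts F6 to 19, because that ring closure runs through the benzylic cation and should give the trans ring from either carbinol epimer.
The fallback sets out from 3 and 13 and comes back to the route at 19.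

Step 10. What may go wrong: loss of the C3 proton from the benzylic cation (elimination to a triarylethene), which lowers the yield and, if the alkene is protonated again, erodes the configuration at C3; capture of the cation by the electron-rich free resorcinol ring; slow acetal cleavage. The fallback closes the ring by substitution with inversion without a free cation. Boronate 16 is treated with HCl in MeOH first, which removes the three MOM groups and leaves the C–B bond, to give the triphenolic B(mac) boronate F7. NaBO3·4H2O in THF/H2O then oxidises C–B with retention to triol 18, now isolated. Mitsunobu cyclisation (PPh3, diisopropyl azodicarboxylate, THF, 0 °C, high dilution) activates the benzylic alcohol and a ring A phenol displaces it with inversion to give 19. The fallback sets out from 16 and comes back at 19.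

Step 6. What may go wrong: slow hydroboration of the alkyne flanked by two acetal groups, cleavage of MOM ethers by the boron hydride at the temperature needed, or incomplete exchange of catechol for the hindered diol. The fallback replaces hydroboration by olefination. Aldehyde 5 reacts with lithiated bis[(pinacolato)boryl]methane (LiTMP, THF, −78 °C → rt; boron–Wittig reaction) to give the (E)-alkenyl pinacol boronate F8. NaIO4/NH4OAc in acetone/H2O cleaves the pinacol ester to the (E)-alkenylboronic acid F9. Condensation with mac diol 8 (MgSO4, CH2Cl2) gives 10. The fallback sets out from 5 and comes back at 10; alkyne 6 is bypassed.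

**Further compounds**

F1 | step 8 | (4S,5S)-2-[3,5-bis(benzyloxy)phenyl]-4,5-dicyclohexyl-1,3,2-dioxaborolane | B1(O[C@@H](C2CCCCC2)[C@H](C2CCCCC2)O1)c1cc(OCc2ccccc2)cc(OCc2ccccc2)c1
F2 | step 8 | (4S,5S)-2-{(R)-[3,5-bis(benzyloxy)phenyl](chloro)methyl}-4,5-dicyclohexyl-1,3,2-dioxaborolane | Cl[C@@H](c1cc(OCc2ccccc2)cc(OCc2ccccc2)c1)B1O[C@@H](C2CCCCC2)[C@H](C2CCCCC2)O1
F3 | step 8 | (4S,5S)-2-{(S)-[3,5-bis(benzyloxy)phenyl][2,6-bis(methoxymethoxy)-4-(2-(4-(methoxymethoxy)phenyl)ethyl)phenyl]methyl}-4,5-dicyclohexyl-1,3,2-dioxaborolane | B1(O[C@@H](C2CCCCC2)[C@H](C2CCCCC2)O1)[C@H](c1c(OCOC)cc(CCc2ccc(OCOC)cc2)cc1OCOC)c1cc(OCc2ccccc2)cc(OCc2ccccc2)c1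
F4 | step 8 | (4S,5S)-2-{(1R,2S)-2-[3,5-bis(benzyloxy)phenyl]-2-[2,6-bis(methoxymethoxy)-4-(2-(4-(methoxymethoxy)phenyl)ethyl)phenyl]-1-chloroethyl}-4,5-dicyclohexyl-1,3,2-dioxaborolane | Cl[C@H](B1O[C@@H](C2CCCCC2)[C@H](C2CCCCC2)O1)[C@H](c1c(OCOC)cc(CCc2ccc(OCOC)cc2)cc1OCOC)c1cc(OCc2ccccc2)cc(OCc2ccccc2)c1
F5 | step 8 | (4S,5S)-2-{(1S,2S)-1-[4-(benzyloxy)phenyl]-2-[3,5-bis(benzyloxy)phenyl]-2-[2,6-bis(methoxymethoxy)-4-(2-(4-(methoxymethoxy)phenyl)ethyl)phenyl]ethyl}-4,5-dicyclohexyl-1,3,2-dioxaborolane | B1(O[C@@H](C2CCCCC2)[C@H](C2CCCCC2)O1)[C@H](c1ccc(OCc2ccccc2)cc1)[C@H](c1c(OCOC)cc(CCc2ccc(OCOC)cc2)cc1OCOC)c1cc(OCc2ccccc2)cc(OCc2ccccc2)c1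
F6 | step 8 | (1S,2S)-1-[4-(benzyloxy)phenyl]-2-[3,5-bis(benzyloxy)phenyl]-2-{2,6-bis(methoxymethoxy)-4-[2-(4-(methoxymethoxy)phenyl)ethyl]phenyl}ethan-1-ol | O[C@H](c1ccc(OCc2ccccc2)cc1)[C@H](c1c(OCOC)cc(CCc2ccc(OCOC)cc2)cc1OCOC)c1cc(OCc2ccccc2)cc(OCc2ccccc2)c1
F7 | step 10 | B(mac) ester of (1R,2S)-1-[4-(benzyloxy)phenyl]-2-[3,5-bis(benzyloxy)phenyl]-2-{2,6-dihydroxy-4-[2-(4-hydroxyphenyl)ethyl]phenyl}ethylboronic acid | B1(O[C@]2(C)c3cccc4cccc(c34)[C@]2(C)O1)[C@@H](c1ccc(OCc2ccccc2)cc1)[C@H](c1c(O)cc(CCc2ccc(O)cc2)cc1O)c1cc(OCc2ccccc2)cc(OCc2ccccc2)c1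
F8 | step 6 | 2-[(E)-2-{2,6-bis(methoxymethoxy)-4-[2-(4-(methoxymethoxy)phenyl)ethyl]phenyl}ethenyl]-4,4,5,5-tetramethyl-1,3,2-dioxaborolane | COCOc1ccc(CCc2cc(OCOC)c(/C=C/B3OC(C)(C)C(C)(C)O3)c(OCOC)c2)cc1
F9 | step 6 | (E)-2-{2,6-bis(methoxymethoxy)-4-[2-(4-(methoxymethoxy)phenyl)ethyl]phenyl}ethenylboronic acid | COCOc1ccc(CCc2cc(OCOC)c(/C=C/B(O)O)c(OCOC)c2)cc1
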